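The candidate steps put the same coupling partner and the same free catalyst into both substrate rates, each first-order in its own substrate, so the ratio s = ln l / ln r stays fixed during a run, where l and r are the fractions left of the left-handed and right-handed substrate, each of its own charge. This is the selectivity factor, and s = 1 is the symmetric case, with zero excess.

| setting | Wednesday's | Thursday's | Tuesday's | flask |
|---|---|---|---|---|
| left-handed substrate | 0.50 M | 0.50 M | 1 M | 0.50 M |
| right-handed substrate | 0.50 M | 0.50 M | 1 M | 0.50 M |
| gas | 19 mM (held) | 19 mM (held) | 19 mM (held) | 19 mM (held) |
| free catalyst | 0.041 mol% | 0.091 mol% | 0.061 mol% | 0.061 mol% |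
| remark | run made earlier | run made earlier | run made earlier |  |
| time |  |  |  | 2.0 h |

| run | time / min | right-handed substrate / % | left-handed substrate / % |
|---|---|---|---|
| Wednesday's | 15.0 | 22.7 | 10.7 |
| Wednesday's | 30.0 | 14.3 | 3.3 |
| Wednesday's | 40.0 | 11.0 | 3.5 |
| Wednesday's | 60.0 | 7.3 | 0.2 |
| Wednesday's | 80.0 | 3.7 | 0.4 |
| Thursday's | 6.00 | 31.5 | 18.5 |
| Thursday's | 10.0 | 21.6 | 6.8 |
| Thursday's | 20.0 | 7.6 | 1.0 |
| Thursday's | 40.0 | 2.0 | 0 |
| Thursday's | 80.0 | 0 | 1.2 |
| Tuesday's | 6.00 | 35.9 | 30.1 |
| Tuesday's | 20.0 | 10.6 | 3.0 |
| Tuesday's | 30.0 | 7.2 | 1.0 |
| Tuesday's | 50.0 | 0.3 | 1.3 |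
| Tuesday's | 80.0 | 1.4 | 0 |

(readings scatter by 1 percentage point)

- whether the excess of right-handed substrate over left-handed substrate among what is left of the two reaches 80 % by 2.0 h (yes / no)
- the highest excess of right-handed substrate over left-handed substrate among what is left of the two up to 2.0 h

- free catalyst is single-handed; left-handed substrate and right-handed substrate are mirror images of each other, charged as a racemate, each of them at the stated concentration
- at the start none of coupling partner is dissolved
- the numbers in the tables scatter by 1 percentage point (one standard deviation)
- candidate steps: coupling partner + free catalyst + left-handed substrate -> free catalyst + left-handed product; coupling partner + free catalyst + right-handed substrate -> free catalyst + right-handed product; free catalyst <-> dormant form; free catalyst -> spent catalyst; gas <-> coupling partner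

1. I pooled one reading from each run, Wednesday's at 30.0 min, Tuesday's at 20.0 min and Thursday's at 6.00 min, and divided the summed logarithms: s = 2.00, a reading with its scatter.

2. I kept the ledger on the substrates, the limiting reagent, in percent of both charged. An excess of 80 % demands l/r = 0.111, hence r = 0.111.

3. At that point the flask's books, as I reckoned them, read: right-handed substrate 5.54 %, left-handed substrate 0.616 %, right-handed product 44.5 %, left-handed product 49.4 %.

4. Wednesday's run, with less catalyst than the flask, read 3.7 % of right-handed substrate at 80.0 min, already below the ledger's entry. So I expected yes. With s, that reading gives an excess of 86.2 % in Wednesday's run, and I expected the top in the flask, which had more catalyst and a longer time, to stand above that estimate.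

5. The forecast said yes, with a top of 98 %: “The value is rising throughout, so the top comes at the end”.

    coupling partner + free catalyst + left-handed substrate → free catalyst + left-handed product (k = 62000 L² mol⁻² min⁻¹)
    coupling partner + free catalyst + right-handed substrate → free catalyst + right-handed product (k = 31000 L² mol⁻² min⁻¹)
    free catalyst ⇌ dormant form (K = 5.90, k = 0.0540 min⁻¹)
    free catalyst → spent catalyst (k = 0.00500 min⁻¹)
    gas ⇌ coupling partner, rate k5*(csat - [coupling partner]) (kL = 7.20 min⁻¹)

The flask's answer was yes, with a top of 96.7 %. It reached 80 % at 0.650 h with 5.56 % of right-handed substrate left, where the ledger had 5.54 %. At 1.00 h the flask's catalyst stood at 13.7 % free, 76.2 % dormant and 10.1 % spent, yet 3.10 % of right-handed substrate with s gives 0.192 % of left-handed substrate, and the flask held 0.192 %. In Tuesday's run at 30.0 min, the reading of 7.2 % of right-handed substrate with s gives 1.04 % of left-handed substrate, and the reading was 1.0 %.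

Readings and results were computed for substances that don't exist.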